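**Plan**

1. Ring numbering used throughout: C1 = C(CH3)OH, C2 = CH carrying the pentenyl arm, C3 = quaternary carbon, C4 = CHBr, C5/C6 = CH2. The retrosynthesis cuts, in this order: the terminal alkene of the C3 arm (cross-metathesis), the Cβ–Cγ bond of the C2 arm (lithiation–borylation) and one CH2 before it (Matteson), C4–Br (back to a C4 ketone), the C3–allyl bond (enolate allylation), the ring bond C1–C2, and the C3–C4 bond (crotylboration).
2. Enabling feature: the array C1(OH)(CH3)–C2H–CH2, a tertiary carbinol of the cyclohexane ring bonded to a ring CH whose exocyclic carbon is a CH2. This is the retron of a reductive ketone–alkene (ketyl–olefin) coupling. A boryl group on that CH2 activates the alkene and remains as the handle for the side chain.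
3. Forward: 4-oxopentanal and a (Z)-crotyl boronate give an acyclic keto alcohol; cross-metathesis gives the alkenyl boronate; the SmI2 cyclisation closes the only ring (C1–C2). Then follow C4 oxidation, C3 allylation, C4 reduction and bromination, two boron homologations, a last cross-metathesis and desilylation.
4. Stereochemistry: the C3/C4 centres from the catalyst-controlled crotylboration are temporary helpers that steer the ring closure and are erased at the C4 ketone stage. C2 and C1 come from the chair transition state of the ring closure, quaternary C3 from allylation anti to the C2 arm, and C4–Br from equatorial hydride delivery followed by SN2 inversion. The side-chain carbinol comes from (R)-but-3-en-2-ol by stereospecific lithiation–borylation.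

Key step: step 4

Remark: the (R) enantiomer of the phosphoric acid is assumed to direct the crotyl group to the Re face of the aldehyde, as in related allylborations; if the sense is opposite, the (S) acid is used.

**Route**

Step 1
Reactants: 1 hex-5-en-2-one
Product: 3 4-oxopentanal, via ozonide 2 (not isolated)
Conditions: O3, CH2Cl2, −78 °C; then PPh3, −78 °C to rt
Reagents that add atoms: ozone [O-][O+]=O
Why: Ozonolysis with reductive work-up cleaves only the terminal alkene, the ketone being inert, and no stereocenter is formed.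

Step 2
Reactants: 3 4-oxopentanal; 4 2-[(2Z)-but-2-en-1-yl]-4,4,5,5-tetramethyl-1,3,2-dioxaborolane
Product: 6 (5S,6S)-5-hydroxy-6-methyloct-7-en-2-one, via borate ester 5 (not isolated)
Conditions: (R)-TRIP [(R)-3,3′-bis(2,4,6-triisopropylphenyl)-1,1′-binaphthyl-2,2′-diyl hydrogen phosphate] (5 mol%), 4 Å molecular sieves, toluene, −30 °C; then H2O
Reagents that add atoms: none
Why: Chiral phosphoric acid-catalysed crotylboration is aldehyde-selective and proceeds through a closed chair transition state, so the (Z)-crotyl geometry should give the syn methyl/hydroxyl pair and Re-face attack under the (R)-acid the (5S,6S) isomer.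

Step 3
Reactants: 6 (5S,6S)-5-hydroxy-6-methyloct-7-en-2-one; 7 2-ethenyl-4,4,5,5-tetramethyl-1,3,2-dioxaborolane
Product: 8 (5S,6S,7E)-5-hydroxy-6-methyl-8-(4,4,5,5-tetramethyl-1,3,2-dioxaborolan-2-yl)oct-7-en-2-one
Conditions: second-generation Hoveyda–Grubbs catalyst (5 mol%), CH2Cl2, 40 °C
Reagents that add atoms: none
Why: Olefin cross-metathesis of the monosubstituted alkene with the vinyl boronate should give the (E)-alkenyl boronate with loss of ethene, the free hydroxyl and the ketone being tolerated and both stereocenters untouched.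

Step 4
Reactants: 8 (5S,6S,7E)-5-hydroxy-6-methyl-8-(4,4,5,5-tetramethyl-1,3,2-dioxaborolan-2-yl)oct-7-en-2-one
Product: 9 (1S,2S,3S,4S)-1,3-dimethyl-2-[(4,4,5,5-tetramethyl-1,3,2-dioxaborolan-2-yl)methyl]cyclohexane-1,4-diol
Conditions: SmI2 (2.5 equiv), HMPA (8 equiv), t-BuOH (2 equiv), THF, −78 °C to 0 °C
Reagents that add atoms: none
Why: Proposed new method: single-electron transfer from HMPA-ligated samarium diiodide to the methyl ketone gives a samarium ketyl that adds 6-exo-trig to the alkene carbon remote from boron; the α-boryl radical is then reduced to an α-boryl organosamarium and protonated by t-BuOH, which closes the bond C1–C2 and leaves the CH2–B handle. The closest known reaction types are the samarium diiodide ketyl–olefin cyclisation onto α,β-unsaturated esters and the addition of α-oxygenated radicals to alkenyl boronic esters, the boryl group taking the role of the ester as radical-stabilising acceptor. The six-membered ring closes in the 6-exo mode through a chair transition state. C2 is set by the existing syn C3-methyl/C4-hydroxyl pair, which can both be equatorial in only one chair and so places the alkenyl boronate equatorial, cis to the C4 oxygen and trans to the C3 methyl; C1 is set by the bulky HMPA-solvated O–Sm group, which takes the equatorial site anti to the alkene and leaves the methyl axial (C3 carries only hydrogen axial at this stage), so that OH is trans to the CH2B arm. The step needs 6-exo over 7-endo regioselectivity, secured by the radical-stabilising boron on the distal alkene carbon, and a non-chelated pathway, secured by HMPA saturating the samarium so that the free C4 hydroxyl cannot bridge to the ketyl.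

Step 5
Reactants: 9 (1S,2S,3S,4S)-1,3-dimethyl-2-[(4,4,5,5-tetramethyl-1,3,2-dioxaborolan-2-yl)methyl]cyclohexane-1,4-diol
Product: 10 (2S,3S,4S)-4-hydroxy-2,4-dimethyl-3-[(4,4,5,5-tetramethyl-1,3,2-dioxaborolan-2-yl)methyl]cyclohexan-1-one
Conditions: Dess–Martin periodinane, CH2Cl2, 0 °C to rt
Reagents that add atoms: none
Why: Dess–Martin oxidation converts the secondary C4 hydroxyl into the ketone needed to functionalise C3, while the tertiary C1 hydroxyl and the boronic ester are not oxidised; the C3 stereocenter becomes enolisable and is re-set in step 7.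

Step 6
Reactants: 10 (2S,3S,4S)-4-hydroxy-2,4-dimethyl-3-[(4,4,5,5-tetramethyl-1,3,2-dioxaborolan-2-yl)methyl]cyclohexan-1-one
Product: 11 trimethyl({(3S,4S)-2,4-dimethyl-3-[(4,4,5,5-tetramethyl-1,3,2-dioxaborolan-2-yl)methyl]-4-[(trimethylsilyl)oxy]cyclohex-1-en-1-yl}oxy)silane
Conditions: TMSCl, NaI, Et3N, MeCN, rt
Reagents that add atoms: chlorotrimethylsilane C[Si](C)(C)Cl
Why: Silyl enol ether formation with iodotrimethylsilane made in situ is under thermodynamic control and should favour the more substituted C3=C4 enol ether, and the same reagent silylates the tertiary C1 hydroxyl, which then stays masked until the last step.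

Step 7
Reactants: 11 trimethyl({(3S,4S)-2,4-dimethyl-3-[(4,4,5,5-tetramethyl-1,3,2-dioxaborolan-2-yl)methyl]-4-[(trimethylsilyl)oxy]cyclohex-1-en-1-yl}oxy)silane; 12 methyl prop-2-en-1-yl carbonate
Product: 13 (2S,3S,4S)-2,4-dimethyl-2-(prop-2-en-1-yl)-3-[(4,4,5,5-tetramethyl-1,3,2-dioxaborolan-2-yl)methyl]-4-[(trimethylsilyl)oxy]cyclohexan-1-one
Conditions: Pd2(dba)3 (2.5 mol%), dppe (6 mol%), THF, 65 °C
Reagents that add atoms: none
Why: Palladium-catalysed Tsuji–Trost allylation of a silyl enol ether is regiospecific, and the allyl group should add to the face of C3 anti to the C2 arm and to the axial C1 methyl, which sets the quaternary centre with methyl cis to the C2 arm.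

Step 8
Reactants: 13 (2S,3S,4S)-2,4-dimethyl-2-(prop-2-en-1-yl)-3-[(4,4,5,5-tetramethyl-1,3,2-dioxaborolan-2-yl)methyl]-4-[(trimethylsilyl)oxy]cyclohexan-1-one
Product: 14 (1R,2S,3S,4S)-2,4-dimethyl-2-(prop-2-en-1-yl)-3-[(4,4,5,5-tetramethyl-1,3,2-dioxaborolan-2-yl)methyl]-4-[(trimethylsilyl)oxy]cyclohexan-1-ol
Conditions: LiBH(s-Bu)3 (L-Selectride), THF, −78 °C; then H2O
Reagents that add atoms: none
Why: Hydride reduction with the bulky LiBH(s-Bu)3 occurs by equatorial attack on the ketone next to the quaternary carbon, which should give the axial C4 alcohol trans to the C3 methyl; the non-oxidative work-up keeps the boronic ester.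

Step 9
Reactants: 14 (1R,2S,3S,4S)-2,4-dimethyl-2-(prop-2-en-1-yl)-3-[(4,4,5,5-tetramethyl-1,3,2-dioxaborolan-2-yl)methyl]-4-[(trimethylsilyl)oxy]cyclohexan-1-ol
Product: 15 2-{[(1S,2S,3S,6S)-3-bromo-2,6-dimethyl-2-(prop-2-en-1-yl)-6-[(trimethylsilyl)oxy]cyclohexyl]methyl}-4,4,5,5-tetramethyl-1,3,2-dioxaborolane
Conditions: CBr4, PPh3, CH2Cl2, 0 °C to 40 °C
Reagents that add atoms: tetrabromomethane BrC(Br)(Br)Br
Why: The Appel reaction displaces the alkoxyphosphonium ion by bromide in an SN2 step with inversion, so the axial alcohol should give the equatorial bromide cis to the C3 methyl, as known for axial neopentylic cyclohexanols.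

Step 10
Reactants: 15 2-{[(1S,2S,3S,6S)-3-bromo-2,6-dimethyl-2-(prop-2-en-1-yl)-6-[(trimethylsilyl)oxy]cyclohexyl]methyl}-4,4,5,5-tetramethyl-1,3,2-dioxaborolane
Product: 17 2-{2-[(1S,2S,3S,6S)-3-bromo-2,6-dimethyl-2-(prop-2-en-1-yl)-6-[(trimethylsilyl)oxy]cyclohexyl]ethyl}-4,4,5,5-tetramethyl-1,3,2-dioxaborolane, via chloromethyl boronate complex 16 (not isolated)
Conditions: ICH2Cl, n-BuLi, THF, −78 °C to rt
Reagents that add atoms: chloroiodomethane ClCI
Why: Matteson homologation: (chloromethyl)lithium made in situ adds to boron and the alkyl group migrates with loss of chloride, which inserts one CH2 without touching a stereocenter, the hindered secondary bromide being inert to n-BuLi at −78 °C.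

Step 11
Reactants: 18 (2R)-but-3-en-2-ol
Product: 19 (2R)-but-3-en-2-yl N,N-di(propan-2-yl)carbamate
Conditions: i-Pr2NCOCl, Et3N, DMAP (cat.), CH2Cl2, 40 °C
Reagents that add atoms: N,N-di(propan-2-yl)carbamoyl chloride CC(C)N(C(C)C)C(Cl)=O
Why: Carbamoylation of the secondary alcohol gives the directing carbamate needed for lithiation and does not involve the stereocenter.

Step 12
Reactants: 19 (2R)-but-3-en-2-yl N,N-di(propan-2-yl)carbamate; 17 2-{2-[(1S,2S,3S,6S)-3-bromo-2,6-dimethyl-2-(prop-2-en-1-yl)-6-[(trimethylsilyl)oxy]cyclohexyl]ethyl}-4,4,5,5-tetramethyl-1,3,2-dioxaborolane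
Product: 23 (3S)-5-{(1S,2S,3S,6S)-3-bromo-2,6-dimethyl-2-(prop-2-en-1-yl)-6-[(trimethylsilyl)oxy]cyclohexyl}-3-methylpent-1-en-3-ol, via lithiated carbamate 20 (not isolated), via boronate complex 21 (not isolated), via tertiary boronic ester 22 (not isolated)
Conditions: s-BuLi, TMEDA, Et2O, −78 °C; then 17, −78 °C to 35 °C; then NaBO3·4H2O, THF/H2O, rt
Reagents that add atoms: sodium perborate [Na+].[O-]OB=O
Why: Lithiation–borylation–oxidation: the carbamate is deprotonated with retention, boron adds with retention, the primary alkyl group migrates from boron to carbon with inversion and the C–B bond is oxidised with retention, so the alkyl group takes the place of the carbinol hydrogen of the (R)-alcohol and the (S) tertiary allylic alcohol should result.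

Step 13
Reactants: 23 (3S)-5-{(1S,2S,3S,6S)-3-bromo-2,6-dimethyl-2-(prop-2-en-1-yl)-6-[(trimethylsilyl)oxy]cyclohexyl}-3-methylpent-1-en-3-ol; 24 2-methylbut-3-en-2-ol
Product: 25 (3S)-5-{(1S,2S,3S,6S)-3-bromo-2-[(2E)-4-hydroxy-4-methylpent-2-en-1-yl]-2,6-dimethyl-6-[(trimethylsilyl)oxy]cyclohexyl}-3-methylpent-1-en-3-ol
Conditions: second-generation Hoveyda–Grubbs catalyst (5 mol%), 24 (8 equiv), CH2Cl2, 40 °C
Reagents that add atoms: none
Why: Olefin cross-metathesis of the unhindered allyl group with excess 2-methylbut-3-en-2-ol should give the (E)-disubstituted alkene, the vinyl group on the fully substituted carbinol carbon of the C2 arm being much slower to react.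

Step 14
Reactants: 25 (3S)-5-{(1S,2S,3S,6S)-3-bromo-2-[(2E)-4-hydroxy-4-methylpent-2-en-1-yl]-2,6-dimethyl-6-[(trimethylsilyl)oxy]cyclohexyl}-3-methylpent-1-en-3-ol
Product: 26 (1S,2S,3S,4S)-4-bromo-3-[(2E)-4-hydroxy-4-methylpent-2-en-1-yl]-2-[(3S)-3-hydroxy-3-methylpent-4-en-1-yl]-1,3-dimethylcyclohexan-1-ol
Conditions: HF·pyridine, pyridine, THF, 0 °C
Reagents that add atoms: none
Why: Buffered fluoride cleaves the trimethylsilyl ether without base, which avoids displacement of the trans-1,4 bromide by the C1 alkoxide and ionisation of the tertiary allylic alcohols; no stereocenter is touched.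

**Compound list**

1 | hex-5-en-2-one | CC(=O)CCC=C | starting material
2 | 4-(1,2,4-trioxolan-3-yl)butan-2-one | CC(=O)CCC1OCOO1 | intermediate
3 | 4-oxopentanal | CC(=O)CCC=O | intermediate
4 | 2-[(2Z)-but-2-en-1-yl]-4,4,5,5-tetramethyl-1,3,2-dioxaborolane | C/C=C\CB1OC(C)(C)C(C)(C)O1 | starting material
5 | (5S,6S)-6-methyl-5-[(4,4,5,5-tetramethyl-1,3,2-dioxaborolan-2-yl)oxy]oct-7-en-2-one | C=C[C@H](C)[C@@H](OB1OC(C)(C)C(C)(C)O1)CCC(C)=O | intermediate
6 | (5S,6S)-5-hydroxy-6-methyloct-7-en-2-one | C=C[C@H](C)[C@@H](O)CCC(C)=O | intermediate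
7 | 2-ethenyl-4,4,5,5-tetramethyl-1,3,2-dioxaborolane | C=CB1OC(C)(C)C(C)(C)O1 | starting material
8 | (5S,6S,7E)-5-hydroxy-6-methyl-8-(4,4,5,5-tetramethyl-1,3,2-dioxaborolan-2-yl)oct-7-en-2-one | CC1(C)OB(/C=C/[C@H](C)[C@@H](O)CCC(C)=O)OC1(C)C | intermediate
9 | (1S,2S,3S,4S)-1,3-dimethyl-2-[(4,4,5,5-tetramethyl-1,3,2-dioxaborolan-2-yl)methyl]cyclohexane-1,4-diol | CC1(C)OB(C[C@H]2[C@H](C)[C@@H](O)CC[C@]2(C)O)OC1(C)C | intermediate
10 | (2S,3S,4S)-4-hydroxy-2,4-dimethyl-3-[(4,4,5,5-tetramethyl-1,3,2-dioxaborolan-2-yl)methyl]cyclohexan-1-one | CC1(C)OB(C[C@H]2[C@H](C)C(=O)CC[C@]2(C)O)OC1(C)C | intermediate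
11 | trimethyl({(3S,4S)-2,4-dimethyl-3-[(4,4,5,5-tetramethyl-1,3,2-dioxaborolan-2-yl)methyl]-4-[(trimethylsilyl)oxy]cyclohex-1-en-1-yl}oxy)silane | CC1(C)OB(C[C@H]2C(C)=C(O[Si](C)(C)C)CC[C@]2(C)O[Si](C)(C)C)OC1(C)C | intermediate
12 | methyl prop-2-en-1-yl carbonate | C=CCOC(=O)OC | starting material
13 | (2S,3S,4S)-2,4-dimethyl-2-(prop-2-en-1-yl)-3-[(4,4,5,5-tetramethyl-1,3,2-dioxaborolan-2-yl)methyl]-4-[(trimethylsilyl)oxy]cyclohexan-1-one | CC1(C)OB(C[C@H]2[C@](C)(CC=C)C(=O)CC[C@]2(C)O[Si](C)(C)C)OC1(C)C | intermediate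
14 | (1R,2S,3S,4S)-2,4-dimethyl-2-(prop-2-en-1-yl)-3-[(4,4,5,5-tetramethyl-1,3,2-dioxaborolan-2-yl)methyl]-4-[(trimethylsilyl)oxy]cyclohexan-1-ol | CC1(C)OB(C[C@H]2[C@](C)(CC=C)[C@H](O)CC[C@]2(C)O[Si](C)(C)C)OC1(C)C | intermediate
15 | 2-{[(1S,2S,3S,6S)-3-bromo-2,6-dimethyl-2-(prop-2-en-1-yl)-6-[(trimethylsilyl)oxy]cyclohexyl]methyl}-4,4,5,5-tetramethyl-1,3,2-dioxaborolane | CC1(C)OB(C[C@H]2[C@](C)(CC=C)[C@@H](Br)CC[C@]2(C)O[Si](C)(C)C)OC1(C)C | intermediate
16 | lithium (chloromethyl){[(1S,2S,3S,6S)-3-bromo-2,6-dimethyl-2-(prop-2-en-1-yl)-6-[(trimethylsilyl)oxy]cyclohexyl]methyl}(2,3-dimethylbutane-2,3-diolato)borate | [Li+].ClC[B-]1(C[C@H]2[C@](C)(CC=C)[C@@H](Br)CC[C@]2(C)O[Si](C)(C)C)OC(C)(C)C(C)(C)O1 | intermediate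
17 | 2-{2-[(1S,2S,3S,6S)-3-bromo-2,6-dimethyl-2-(prop-2-en-1-yl)-6-[(trimethylsilyl)oxy]cyclohexyl]ethyl}-4,4,5,5-tetramethyl-1,3,2-dioxaborolane | CC1(C)OB(CC[C@H]2[C@](C)(CC=C)[C@@H](Br)CC[C@]2(C)O[Si](C)(C)C)OC1(C)C | intermediate
18 | (2R)-but-3-en-2-ol | C=C[C@@H](C)O | starting material
19 | (2R)-but-3-en-2-yl N,N-di(propan-2-yl)carbamate | C=C[C@@H](C)OC(=O)N(C(C)C)C(C)C | intermediate
20 | (2R)-2-lithiobut-3-en-2-yl N,N-di(propan-2-yl)carbamate | C=C[C@@]([Li])(C)OC(=O)N(C(C)C)C(C)C | intermediate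
21 | lithium [(2R)-2-{[di(propan-2-yl)carbamoyl]oxy}but-3-en-2-yl]{2-[(1S,2S,3S,6S)-3-bromo-2,6-dimethyl-2-(prop-2-en-1-yl)-6-[(trimethylsilyl)oxy]cyclohexyl]ethyl}(2,3-dimethylbutane-2,3-diolato)borate | [Li+].C=C[C@@]([B-]1(CC[C@H]2[C@](C)(CC=C)[C@@H](Br)CC[C@]2(C)O[Si](C)(C)C)OC(C)(C)C(C)(C)O1)(C)OC(=O)N(C(C)C)C(C)C | intermediate
22 | 2-[(3R)-5-{(1S,2S,3S,6S)-3-bromo-2,6-dimethyl-2-(prop-2-en-1-yl)-6-[(trimethylsilyl)oxy]cyclohexyl}-3-methylpent-1-en-3-yl]-4,4,5,5-tetramethyl-1,3,2-dioxaborolane | C=C[C@@](CC[C@H]1[C@](C)(CC=C)[C@@H](Br)CC[C@]1(C)O[Si](C)(C)C)(C)B1OC(C)(C)C(C)(C)O1 | intermediate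
23 | (3S)-5-{(1S,2S,3S,6S)-3-bromo-2,6-dimethyl-2-(prop-2-en-1-yl)-6-[(trimethylsilyl)oxy]cyclohexyl}-3-methylpent-1-en-3-ol | C=C[C@@](C)(O)CC[C@H]1[C@](C)(CC=C)[C@@H](Br)CC[C@]1(C)O[Si](C)(C)C | intermediate
24 | 2-methylbut-3-en-2-ol | C=CC(C)(C)O | starting material
25 | (3S)-5-{(1S,2S,3S,6S)-3-bromo-2-[(2E)-4-hydroxy-4-methylpent-2-en-1-yl]-2,6-dimethyl-6-[(trimethylsilyl)oxy]cyclohexyl}-3-methylpent-1-en-3-ol | C=C[C@@](C)(O)CC[C@H]1[C@](C)(C/C=C/C(C)(C)O)[C@@H](Br)CC[C@]1(C)O[Si](C)(C)C | intermediate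
26 | (1S,2S,3S,4S)-4-bromo-3-[(2E)-4-hydroxy-4-methylpent-2-en-1-yl]-2-[(3S)-3-hydroxy-3-methylpent-4-en-1-yl]-1,3-dimethylcyclohexan-1-ol | C=C[C@@](C)(O)CC[C@H]1[C@](C)(C/C=C/C(C)(C)O)[C@@H](Br)CC[C@]1(C)O | target

**Step count and risks**

Total step count: 14. Longest linear sequence: 13 steps (steps 1–10 and 12–14; step 11 prepares the carbamate).

Steps most likely to fail:

1. Step 4 (Proposed new method). The ketyl may be reduced further to the secondary alcohol, or may add too slowly to the alkenyl boronate, so that ring closure does not compete. The fallback uses known chemistry, sets out from 6 and comes back at 9. Cross-metathesis of 6 with methyl acrylate gives methyl (2E,4S,5S)-5-hydroxy-4-methyl-8-oxonon-2-enoate F1. The established samarium diiodide ketyl–olefin cyclisation onto the enoate (SmI2, HMPA, t-BuOH, THF) should give, through the same chair, methyl 2-[(1S,2S,3S,6S)-3,6-dihydroxy-2,6-dimethylcyclohexyl]acetate F2. Saponification with LiOH gives 2-[(1S,2S,3S,6S)-3,6-dihydroxy-2,6-dimethylcyclohexyl]acetic acid F3. DIC and N-hydroxyphthalimide give the redox-active ester 1,3-dioxo-1,3-dihydro-2H-isoindol-2-yl 2-[(1S,2S,3S,6S)-3,6-dihydroxy-2,6-dimethylcyclohexyl]acetate F4. Light-driven decarboxylative borylation with B2cat2, followed by pinacol and Et3N, then gives 9.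

2. Step 9. At the neopentylic carbinol, elimination toward C5 or a 1,2-shift of the anti-periplanar C3 methyl may outrun substitution. The fallback sets out from 14 and comes back at 15. Tf2O and pyridine at −40 °C give the isolated sulfonate (1R,2S,3S,4S)-2,4-dimethyl-2-(prop-2-en-1-yl)-3-[(4,4,5,5-tetramethyl-1,3,2-dioxaborolan-2-yl)methyl]-4-[(trimethylsilyl)oxy]cyclohexyl trifluoromethanesulfonate F5. Displacement with LiBr in toluene/THF at low temperature should proceed with inversion to 15.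

3. Step 6. Enolisation toward C5 may compete (poor regioselectivity of the thermodynamic silylation), which would carry the allyl group to the wrong carbon in step 7. The fallback sets out from 10 and comes back at 13. Kinetic enolisation (LDA, TMSCl, THF, −78 °C) gives the less substituted enol ether trimethyl({(4S,5S,6S)-4,6-dimethyl-5-[(4,4,5,5-tetramethyl-1,3,2-dioxaborolan-2-yl)methyl]-4-[(trimethylsilyl)oxy]cyclohex-1-en-1-yl}oxy)silane F6. Saegusa–Ito oxidation (Pd(OAc)2, MeCN) gives (4S,5S,6S)-4,6-dimethyl-5-[(4,4,5,5-tetramethyl-1,3,2-dioxaborolan-2-yl)methyl]-4-[(trimethylsilyl)oxy]cyclohex-2-en-1-one F7. This enone has an acidic hydrogen only at C3, because its γ-carbon C1 is fully substituted. LDA followed by allyl bromide therefore alkylates C3, anti to the C2 arm, to give (4S,5S,6S)-4,6-dimethyl-6-(prop-2-en-1-yl)-5-[(4,4,5,5-tetramethyl-1,3,2-dioxaborolan-2-yl)methyl]-4-[(trimethylsilyl)oxy]cyclohex-2-en-1-one F8. Conjugate reduction of the enone with [(Ph3P)CuH]6 returns 13.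

**Further compounds**

F1 | step 4 | methyl (2E,4S,5S)-5-hydroxy-4-methyl-8-oxonon-2-enoate | COC(=O)/C=C/[C@H](C)[C@@H](O)CCC(C)=O
F2 | step 4 | methyl 2-[(1S,2S,3S,6S)-3,6-dihydroxy-2,6-dimethylcyclohexyl]acetate | COC(=O)C[C@H]1[C@H](C)[C@@H](O)CC[C@]1(C)O
F3 | step 4 | 2-[(1S,2S,3S,6S)-3,6-dihydroxy-2,6-dimethylcyclohexyl]acetic acid | OC(=O)C[C@H]1[C@H](C)[C@@H](O)CC[C@]1(C)O
F4 | step 4 | 1,3-dioxo-1,3-dihydro-2H-isoindol-2-yl 2-[(1S,2S,3S,6S)-3,6-dihydroxy-2,6-dimethylcyclohexyl]acetate | O=C(C[C@H]1[C@H](C)[C@@H](O)CC[C@]1(C)O)ON1C(=O)c2ccccc2C1=O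
F5 | step 9 | (1R,2S,3S,4S)-2,4-dimethyl-2-(prop-2-en-1-yl)-3-[(4,4,5,5-tetramethyl-1,3,2-dioxaborolan-2-yl)methyl]-4-[(trimethylsilyl)oxy]cyclohexyl trifluoromethanesulfonate | CC1(C)OB(C[C@H]2[C@](C)(CC=C)[C@H](OS(=O)(=O)C(F)(F)F)CC[C@]2(C)O[Si](C)(C)C)OC1(C)C
F6 | step 6 | trimethyl({(4S,5S,6S)-4,6-dimethyl-5-[(4,4,5,5-tetramethyl-1,3,2-dioxaborolan-2-yl)methyl]-4-[(trimethylsilyl)oxy]cyclohex-1-en-1-yl}oxy)silane | CC1(C)OB(C[C@H]2[C@H](C)C(O[Si](C)(C)C)=CC[C@]2(C)O[Si](C)(C)C)OC1(C)C
F7 | step 6 | (4S,5S,6S)-4,6-dimethyl-5-[(4,4,5,5-tetramethyl-1,3,2-dioxaborolan-2-yl)methyl]-4-[(trimethylsilyl)oxy]cyclohex-2-en-1-one | CC1(C)OB(C[C@H]2[C@H](C)C(=O)C=C[C@]2(C)O[Si](C)(C)C)OC1(C)C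
F8 | step 6 | (4S,5S,6S)-4,6-dimethyl-6-(prop-2-en-1-yl)-5-[(4,4,5,5-tetramethyl-1,3,2-dioxaborolan-2-yl)methyl]-4-[(trimethylsilyl)oxy]cyclohex-2-en-1-one | CC1(C)OB(C[C@H]2[C@](C)(CC=C)C(=O)C=C[C@]2(C)O[Si](C)(C)C)OC1(C)C
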